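The sulfate ester bond S–O3' is traced back to a five-membered cyclic sulfate spanning the vicinal oxygens O3' and O4' of ring B. The key step closes this 1,3,2-dioxathiole 2,2-dioxide ring in one operation, forming both O–S bonds, on 5,7-di-O-benzyl tricetin: a flavone whose ring A oxygens O5 and O7 are benzylated and whose ring B carries the free contiguous triol O3'/O4'/O5'. It exploits two features: the pairs O3'/O4' and O4'/O5' are equivalent by the local symmetry of ring B, and O4', para to C2 and conjugated through C2=C3 with the C4 carbonyl, is the best leaving group, so hydrolysis should leave the sulfate on O3'.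

Key step: step 6

Assumption: the aryl sulfate monoesters 11 and 12 would be handled as their potassium salts (cation from the buffer); they are drawn and balanced as the free acids, the form in which the target is written.

Step 1
Reactants: 1 2',4',6'-trihydroxyacetophenone
Product: 2 phloroacetophenone dibenzyl ether (4',6'-bis(benzyloxy)-2'-hydroxyacetophenone)
Conditions: BnBr (2.1 equiv), K2CO3, DMF, rt
Reagents that add atoms: benzyl bromide, BrCc1ccccc1
Why: Williamson O-benzylation should take the two non-chelated phenols, while the 2'-OH, hydrogen-bonded to the acetyl carbonyl and therefore the least acidic and least nucleophilic, should stay free with two equivalents of halide.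

Step 2
Reactants: 3 3,4,5-trihydroxybenzaldehyde
Product: 4 tris-MOM gallaldehyde (3,4,5-tris(methoxymethoxy)benzaldehyde)
Conditions: MOMCl (3.6 equiv), K2CO3, acetone, 0 °C → 40 °C, N2
Reagents that add atoms: chloromethyl methyl ether, COCCl
Why: Exhaustive O-alkylation of the three phenoxides with the reactive α-chloro ether (methoxymethyl ether formation) should give base-stable, acid-labile protection that is orthogonal to the benzyl ethers of ring A.

Step 3
Reactants: 2 phloroacetophenone dibenzyl ether; 4 tris-MOM gallaldehyde
Product: 5 (E)-4',6'-bis(benzyloxy)-2'-hydroxy-3,4,5-tris(methoxymethoxy)chalcone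
Conditions: KOH (50% aq.), EtOH–THF, rt
Reagents that add atoms: none
Why: Claisen–Schmidt condensation, in which the methyl ketone enolate adds to the non-enolisable aldehyde and E1cB dehydration follows in the flask, should give the thermodynamically favoured E-enone, and both ether types are inert to hydroxide.

Step 4
Reactants: 5 (E)-4',6'-bis(benzyloxy)-2'-hydroxy-3,4,5-tris(methoxymethoxy)chalcone
Product: 6 5,7-bis(benzyloxy)-3',4',5'-tris(methoxymethoxy)flavone
Conditions: I2 (10 mol%), DMSO, 120 °C
Reagents that add atoms: none
Why: Iodine–DMSO oxidative cyclisation of a 2'-hydroxychalcone (conjugate closure of the 2'-OH onto the enone and iodine-mediated dehydrogenation across C2–C3) should give the flavone, with DMSO reoxidising HI so that a catalytic amount of I2 suffices and acid exposure of the acetals and of the peri benzyl ether stays low.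

Step 5
Reactants: 6 5,7-bis(benzyloxy)-3',4',5'-tris(methoxymethoxy)flavone
Product: 7 5,7-di-O-benzyl tricetin (5,7-bis(benzyloxy)-3',4',5'-trihydroxyflavone)
Conditions: HCl (2 M aq.), MeOH–THF, 45 °C, Ar
Reagents that add atoms: none
Why: Acid-catalysed acetal exchange with methanol should remove the three aryl methoxymethyl ethers under conditions too mild to cleave aryl benzyl ethers, and argon protects the oxidation-prone ring B triol.

Step 6
Reactants: 7 5,7-di-O-benzyl tricetin; 8 1,1'-sulfonyldiimidazole
Product: 10 5,7-di-O-benzyl tricetin 3',4'-cyclic sulfate, via 4'-O-imidazolylsulfonyl triol 9 (not isolated)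
Conditions: 8 (1.05 equiv), KF (spray-dried, 5 equiv), THF–MeCN, 0 °C → rt, 0.01 M, slow addition of 7, Ar
Reagents that add atoms: 1,1'-sulfonyldiimidazole (8), O=S(=O)(n1ccnc1)n1ccnc1
Why: Proposed new method: with fluoride as base, the most acidic phenol O4'–H (para to C2, conjugated through C2=C3 with C4=O) should displace one imidazole at the sulfur of 8 to give imidazolylsulfonate 9, and the neighbouring O3' phenoxide (equivalently O5') should then displace the second imidazole intramolecularly. The closest known reaction type is the conversion of simple catechols into 1,3,2-benzodioxathiole 2,2-dioxides with sulfuryl-transfer reagents such as 8 or SO2Cl2; a pyrogallol-type flavone triol has not been bridged in this way. The ring closes by 5-exo attack of an ortho oxygen at tetrahedral sulfur, a closure open only to vicinal oxygens, because a bridge from O3' to O5' would need an impossibly strained meta-linked ring. No stereocentre is formed. The step needs a single bridge and no intermolecular sulfuryl transfer: the two vicinal pairs are identical by the symmetry of ring B, so either closure gives 10; the remaining hydroxyl is deactivated by the electron-poor sulfate ring; one equivalent of 8, high dilution and slow addition of 7 favour ring closure over oligomer formation; and O5 and O7 are blocked as benzyl ethers.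

Step 7
Reactants: 10 5,7-di-O-benzyl tricetin 3',4'-cyclic sulfate
Product: 11 5,7-di-O-benzyl tricetin 3'-sulfate
Conditions: KHCO3/K2CO3 buffer (pH 9), THF–H2O (degassed), 0 °C → rt, Ar
Reagents that add atoms: water, O
Why: Proposed new method: hydroxide or water should attack the strained, strongly electrophilic sulfur of the five-membered aryl cyclic sulfate and break the S–O bond to the better phenoxide leaving group, which should be O4' (para to C2, hence conjugated with the C4 carbonyl, and hydrogen-bonded by the 5'-OH), so the sulfate stays on O3', while a shift of the ring to O4'/O5' through the 5'-phenoxide is degenerate and leads to the same product; the closest known reaction type is the mild alkaline hydrolysis of catechol cyclic sulfates to catechol monosulfates, whose regiochemical course on a hydroxylated flavone ring B is untested.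

Step 8
Reactants: 11 5,7-di-O-benzyl tricetin 3'-sulfate
Product: 12 tricetin 3'-sulfate
Conditions: H2 (1 atm), Pd/C (10 wt%), MeOH–THF, rt
Reagents that add atoms: none
Why: Heterogeneous catalytic hydrogenolysis should cleave the two aryl benzyl ethers, while the aryl sulfate monoester salt, the free phenols and the flavone C2=C3 bond are stable to hydrogen over Pd/C at ambient pressure in neutral medium.

Compound list
1 | 2',4',6'-trihydroxyacetophenone | CC(=O)c1c(O)cc(O)cc1O | starting material
2 | 4',6'-bis(benzyloxy)-2'-hydroxyacetophenone | CC(=O)c1c(O)cc(OCc2ccccc2)cc1OCc1ccccc1 | intermediate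
3 | 3,4,5-trihydroxybenzaldehyde | O=Cc1cc(O)c(O)c(O)c1 | starting material
4 | 3,4,5-tris(methoxymethoxy)benzaldehyde | COCOc1cc(C=O)cc(OCOC)c1OCOC | intermediate
5 | (E)-4',6'-bis(benzyloxy)-2'-hydroxy-3,4,5-tris(methoxymethoxy)chalcone | O=C(/C=C/c1cc(OCOC)c(OCOC)c(OCOC)c1)c1c(O)cc(OCc2ccccc2)cc1OCc1ccccc1 | intermediate
6 | 5,7-bis(benzyloxy)-3',4',5'-tris(methoxymethoxy)flavone | O=c1cc(-c2cc(OCOC)c(OCOC)c(OCOC)c2)oc2cc(OCc3ccccc3)cc(OCc3ccccc3)c12 | intermediate
7 | 5,7-di-O-benzyl tricetin | O=c1cc(-c2cc(O)c(O)c(O)c2)oc2cc(OCc3ccccc3)cc(OCc3ccccc3)c12 | intermediate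
8 | 1,1'-sulfonyldiimidazole | O=S(=O)(n1ccnc1)n1ccnc1 | starting material
9 | 5,7-di-O-benzyl-4'-O-(imidazol-1-ylsulfonyl) tricetin, formed in the flask | O=c1cc(-c2cc(O)c(OS(=O)(=O)n3ccnc3)c(O)c2)oc2cc(OCc3ccccc3)cc(OCc3ccccc3)c12 | intermediate
10 | 5,7-di-O-benzyl tricetin 3',4'-cyclic sulfate (ring B fused to a 1,3,2-dioxathiole 2,2-dioxide across O3'/O4', free 5'-OH) | O=c1cc(-c2cc(O)c3OS(=O)(=O)Oc3c2)oc2cc(OCc3ccccc3)cc(OCc3ccccc3)c12 | intermediate
11 | 5,7-di-O-benzyl tricetin 3'-sulfate | O=c1cc(-c2cc(O)c(O)c(OS(=O)(=O)O)c2)oc2cc(OCc3ccccc3)cc(OCc3ccccc3)c12 | intermediate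
12 | tricetin 3'-sulfate | O=c1cc(-c2cc(O)c(O)c(OS(=O)(=O)O)c2)oc2cc(O)cc(O)c12 | target

Total step count: 8. Longest linear sequence: 7 steps (1 → 2 → 5 → 6 → 7 → 10 → 11 → 12).

Steps most likely to fail

Step 6. The risk is intermolecular sulfuryl transfer to the free ring B hydroxyl of a second molecule, giving oligomeric diaryl sulfates, or sulfonylation of more than one oxygen before the ring closes. The fallback blocks O4' and does not bridge. It sets out from 7: Williamson alkylation with one equivalent of BnBr under weak base (KHCO3, DMF, rt) should select the most acidic ring B phenol and give 5,7,4'-tri-O-benzyl tricetin F1. Sulfation of one of the two equivalent flanking hydroxyls with a limiting amount of SO3·NMe3 (Et3N, DMF, 40 °C) should give 5,7,4'-tri-O-benzyl tricetin 3'-sulfate F2, separable from recovered F1 and from disulfate by reversed-phase chromatography. Hydrogenolysis of the three benzyl ethers (H2, Pd/C, MeOH–THF) comes back to the route at 12.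

Step 7. The risk is insufficient regioselectivity in the ring opening, with O3' departing in place of O4', or oxidative degradation of the electron-rich ring B at basic pH. The fallback fixes the position of the sulfate before it is introduced. It sets out from 7: one equivalent of 1,1'-carbonyldiimidazole (THF, rt) should bridge two vicinal ring B oxygens as 5,7-di-O-benzyl tricetin 4',5'-cyclic carbonate F3. Any migration of the carbonate between the two vicinal pairs is degenerate, so the free hydroxyl is necessarily a terminal one. Sulfation of that hydroxyl with SO3·pyridine (MeCN–DMF, rt) should give 5,7-di-O-benzyl tricetin 4',5'-cyclic carbonate 3'-sulfate F4. Mild hydrolysis of the carbonate (KHCO3, MeOH–H2O, rt), which aryl sulfate salts tolerate, comes back to the route at 11.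

Step 4. The risk is acid-induced loss of methoxymethyl groups or of the peri benzyl group on O5 by the HI formed at 120 °C, followed by oxidation of the phenols so exposed. The fallback separates ring closure from dehydrogenation and avoids HI. It sets out from 5: base-mediated oxa-Michael cyclisation (CH3CO2Na, EtOH, reflux) should give racemic 5,7-bis(benzyloxy)-3',4',5'-tris(methoxymethoxy)flavanone F5. Dehydrogenation with DDQ (dioxane, reflux) comes back to the route at 6.

Further compounds
F1 | step 6 | 5,7,4'-tri-O-benzyl tricetin | O=c1cc(-c2cc(O)c(OCc3ccccc3)c(O)c2)oc2cc(OCc3ccccc3)cc(OCc3ccccc3)c12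
F2 | step 6 | 5,7,4'-tri-O-benzyl tricetin 3'-sulfate | O=c1cc(-c2cc(O)c(OCc3ccccc3)c(OS(=O)(=O)O)c2)oc2cc(OCc3ccccc3)cc(OCc3ccccc3)c12
F3 | step 7 | 5,7-di-O-benzyl tricetin 4',5'-cyclic carbonate | O=c1cc(-c2cc(O)c3OC(=O)Oc3c2)oc2cc(OCc3ccccc3)cc(OCc3ccccc3)c12
F4 | step 7 | 5,7-di-O-benzyl tricetin 4',5'-cyclic carbonate 3'-sulfate | O=c1cc(-c2cc(OS(=O)(=O)O)c3OC(=O)Oc3c2)oc2cc(OCc3ccccc3)cc(OCc3ccccc3)c12
F5 | step 4 | racemic 5,7-bis(benzyloxy)-3',4',5'-tris(methoxymethoxy)flavanone | O=C1CC(c2cc(OCOC)c(OCOC)c(OCOC)c2)Oc2cc(OCc3ccccc3)cc(OCc3ccccc3)c12
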